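**Plan**
- Retrosynthesis, late changes first: the C12 methyl ester comes from the isopropenyl methyl group, the C5 hydroxyl and C4=C15 methylene from a C4=C5 alkene (ene reaction with singlet oxygen), the C8 acetate from a ketone masked as a dioxolane, and the C3 angelate from a C3 ketone.
- Ring A is then cut at C2–C3 and C4–C5: the enone (C3=O, C4=C5) falls to propanal (C3, C4, C15) and a ring B ketone that carries a vinyl group (C1=C2) on quaternary C10.
- What makes this possible: quaternary C10 holds the C5 carbonyl of ring B and the terminal vinyl carbon C2 in a 1,4 relation (C5–C10–C1=C2). Acyl transfer to C2 therefore gives a 1,5-diketone that can close only to the six-membered ring A, and because C10 has no hydrogen the vinyl group cannot isomerise.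
- Forward: ring B from p-benzoquinone monoethylene ketal (C7 by rhodium/BINAP 1,4-addition, C10 by chiral-imine Michael addition), the vinyl group by oxidative decarboxylation, ring A by the hydroacylation/aldol condensation cascade, then adjustment of C3, C8, C5 and C12.
- Stereochemistry: C7 by catalyst control and C10 by auxiliary control; the C10 methyl group then directs C3 (hydride from the alpha face), C8 (bulky hydride from the alpha side) and C5 (singlet oxygen from the alpha face).

Key step: step 7

Remark: bicyclic compounds are numbered as eudesmanes (ring A = C1–C5 and C10, ring B = C5–C10, C14 on C10, C15 on C4, C11–C13 on C7). Alpha is the face opposite the C10 methyl group. The target SMILES is read as the (3S,5S,7R,8R,10R) isomer (3-beta angelate, 5-alpha OH, 8-beta acetate).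

**Route**

Step 1
Reactants: 1 1,4-dioxaspiro[4.5]deca-6,9-dien-8-one; 2 potassium trifluoro(prop-1-en-2-yl)borate
Product: 3 (6R)-6-(prop-1-en-2-yl)-1,4-dioxaspiro[4.5]dec-9-en-8-one
Conditions: [Rh(cod)2]BF4 (3 mol%), (R)-BINAP (3.3 mol%), Et3N, PhMe/H2O, 25 °C
Reagents that add atoms: potassium trifluoro(prop-1-en-2-yl)borate (2), [K+].CC(=C)[B-](F)(F)F
Why: Hayashi–Miyaura asymmetric 1,4-addition, in which the alkenyl rhodium species adds once to one of the two equivalent enone units and the ligand chooses the face; (R)-BINAP is chosen from the model established for cyclohexenone to give the (6R) adduct, which sets C7 of the target.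

Step 2
Reactants: 3 (6R)-6-(prop-1-en-2-yl)-1,4-dioxaspiro[4.5]dec-9-en-8-one
Product: 4 (6R,9RS)-9-methyl-6-(prop-1-en-2-yl)-1,4-dioxaspiro[4.5]decan-8-one
Conditions: LiBH(s-Bu)3, THF, −78 °C; then MeI, −78 → 0 °C
Reagents that add atoms: iodomethane, CI
Why: Conjugate reduction of the beta-unsubstituted enone gives the lithium enolate regiospecifically and iodomethane traps it at C9 (reductive alkylation); the configuration of C9 does not matter because it is planarised in steps 3 and 4.

Step 3
Reactants: 4 (6R,9RS)-9-methyl-6-(prop-1-en-2-yl)-1,4-dioxaspiro[4.5]decan-8-one; 5 (R)-1-phenylethylamine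
Product: 6 N-[(6R)-9-methyl-6-(prop-1-en-2-yl)-1,4-dioxaspiro[4.5]decan-8-ylidene]-(1R)-1-phenylethanamine
Conditions: PhMe, reflux, Dean–Stark (−H2O), no acid
Reagents that add atoms: (R)-1-phenylethylamine (5), C[C@@H](N)c1ccccc1
Why: Imine condensation with azeotropic removal of water; the imine equilibrates with its more substituted secondary enamine, so both C9 epimers of 4 converge.

Step 4
Reactants: 6 the imine from step 3; 7 methyl acrylate
Product: 9 methyl 3-[(6R,9R)-9-methyl-8-oxo-6-(prop-1-en-2-yl)-1,4-dioxaspiro[4.5]decan-9-yl]propanoate, via Michael-adduct imine 8 (not isolated)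
Conditions: methyl acrylate, THF, 40 °C; then AcOH/H2O, 20 °C
Reagents that add atoms: methyl acrylate (7), C=CC(=O)OC; water, O
Why: Deracemising Michael addition of a chiral imine, in which the more substituted secondary enamine adds to the acrylate through a compact aza-ene-like transition state on the face away from the phenyl group of the (R)-auxiliary; this sets the quaternary centre (C10 of the target) under reagent control against the weak bias of the remote isopropenyl group, and aqueous acetic acid then hydrolyses the imine.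

Step 5
Reactants: 9 the keto ester from step 4
Product: 10 3-[(6R,9R)-9-methyl-8-oxo-6-(prop-1-en-2-yl)-1,4-dioxaspiro[4.5]decan-9-yl]propanoic acid
Conditions: LiOH, THF/MeOH/H2O, 20 °C; then HCl (1 M), 0 °C, pH 3
Reagents that add atoms: lithium hydroxide, [Li+].[OH-]
Why: Saponification of the methyl ester, with the dioxolane and both stereocentres stable to base and the acidification kept cold and brief.

Step 6
Reactants: 10 the keto acid from step 5
Product: 11 (6R,9S)-9-ethenyl-9-methyl-6-(prop-1-en-2-yl)-1,4-dioxaspiro[4.5]decan-8-one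
Conditions: Pb(OAc)4, Cu(OAc)2·H2O (cat.), pyridine, PhH, 80 °C
Reagents that add atoms: none
Why: Oxidative decarboxylation with lead tetraacetate, in which the primary alkyl radical is oxidised by divalent copper with loss of a beta-hydrogen to the terminal alkene; the quaternary centre is untouched and its descriptor changes only because the priorities change.

Step 7
Reactants: 11 the vinyl ketone from step 6; 12 propanal
Product: 14 (7R,10R)-8,8-(ethylenedioxy)eudesma-4,11-dien-3-one, via pyridyl ketimine 13 (not isolated)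
Conditions: propanal (5 equiv), RhCl(PPh3)3 (10 mol%), 2-amino-3-methylpyridine (1 equiv), PhCO2H (0.2 equiv), PhMe, 130 °C, sealed tube; aqueous work-up on silica
Reagents that add atoms: propanal (12), CCC=O; water, O
Why: Proposed new method: propanal condenses with 2-amino-3-methylpyridine to an aldimine whose pyridine nitrogen directs monovalent rhodium into the formyl C–H bond, and the iminoacyl rhodium hydride adds across the C1=C2 vinyl group with rhodium on the terminal carbon and reductively eliminates to ketimine 13, which makes C2–C3 by a polarity-reversed acyl transfer (closest known reaction type: chelation-assisted intermolecular hydroacylation of 1-alkenes with aldehydes). Ketimine 13 is the tautomer of the enamine used in the second stage of a Robinson annulation, so under the same amine and benzoic acid its C4 carbon should add to the C5 ketone and lose water, which makes C4=C5 and closes ring A by a 6-(enolendo)-exo-trig aldol condensation; hydrolysis then returns the aminopyridine. No stereocentre is formed: C7 and C10 pass through unchanged and C3 and C5 stay sp2, to be set later from the alpha face. The linear mode of insertion is secured by the vinyl group on quaternary C10, which has no allylic hydrogen and cannot isomerise, and the 1,1-disubstituted isopropenyl group should not insert. The direction of the aldol is secured by ring size, since attack by C2 would give a four-membered ring and the bridged ketol from C6 cannot dehydrate and reverts.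

Step 8
Reactants: 14 the enone from step 7
Product: 15 (3S,7R,10R)-8,8-(ethylenedioxy)eudesma-4,11-dien-3-ol
Conditions: NaBH4, CeCl3·7H2O, MeOH, −20 °C
Reagents that add atoms: none
Why: Luche 1,2-reduction, in which hydride adds pseudo-axially to the half-chair enone from the alpha face and gives the pseudo-equatorial 3-beta (3S) allylic alcohol.

Step 9
Reactants: 15 the allylic alcohol from step 8; 16 angelic acid [(Z)-2-methylbut-2-enoic acid]
Product: 17 (3S,7R,10R)-8,8-(ethylenedioxy)eudesma-4,11-dien-3-yl (Z)-2-methylbut-2-enoate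
Conditions: 16, 2,4,6-Cl3C6H2COCl, Et3N, PhMe, 20 °C; then 15, 80 °C (no DMAP)
Reagents that add atoms: angelic acid (16), C/C=C(/C)C(=O)O
Why: Yamaguchi-type esterification through the mixed anhydride made in the flask, run without a nucleophilic catalyst so that the Z double bond does not isomerise, with retention at C3.

Step 10
Reactants: 17 the angelate from step 9
Product: 18 (3S,7R,10R)-8-oxoeudesma-4,11-dien-3-yl (Z)-2-methylbut-2-enoate
Conditions: PPTS, acetone/H2O, 50 °C
Reagents that add atoms: water, O
Why: Mild acid-catalysed hydrolysis of the dioxolane that should leave the allylic ester intact, keep the isopropenyl double bond out of conjugation and leave the C7 substituent in its equatorial, thermodynamically preferred position.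

Step 11
Reactants: 18 the ketone from step 10
Product: 20 (3S,7R,8R,10R)-8-acetoxyeudesma-4,11-dien-3-yl (Z)-2-methylbut-2-enoate, via lithium 8-alkoxide 19 (not isolated)
Conditions: LiBH(s-Bu)3, THF, −78 °C; then Ac2O, DMAP, −78 → 20 °C
Reagents that add atoms: acetic anhydride, CC(=O)OC(C)=O
Why: Reductive acetylation, in which the bulky borohydride attacks from the equatorial alpha side because the beta face is closed by the syn-axial C10 methyl group; this gives the axial 8-beta (8R) alkoxide cis to the isopropenyl group, which is acetylated in the same flask.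

Step 12
Reactants: 20 the diester from step 11
Product: 22 (3S,5S,7R,8R,10R)-8-acetoxy-5-hydroxyeudesma-4(15),11-dien-3-yl (Z)-2-methylbut-2-enoate, via 5-hydroperoxide 21 (not isolated)
Conditions: O2, tetraphenylporphyrin (cat.), hν (visible), CH2Cl2, −20 °C; then PPh3, 20 °C
Reagents that add atoms: oxygen, O=O
Why: Schenck ene reaction, in which singlet oxygen adds to the electron-rich tetrasubstituted C4=C5 bond from the alpha face and takes a hydrogen from the C15 methyl group (the 6-alpha hydrogen is equatorial and H-3 is deactivated by the geminal acyloxy group); this sets C5 as the 5-alpha hydroperoxide with the C4=C15 methylene, and triphenylphosphine reduces the O–O bond.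

Step 13
Reactants: 22 the tertiary alcohol from step 12
Product: 23 (3S,5S,7R,8R,10R)-8-acetoxy-5,12-dihydroxyeudesma-4(15),11(13)-dien-3-yl (Z)-2-methylbut-2-enoate
Conditions: SeO2 (0.5 equiv), t-BuOOH, CH2Cl2, 20 °C
Reagents that add atoms: selenium dioxide, O=[Se]=O; tert-butyl hydroperoxide, CC(C)(C)OO
Why: Selenium dioxide allylic hydroxylation (ene reaction at the terminal carbon, then 2,3-sigmatropic shift) of the only alkene with a reactive allylic methyl group, since the C4=C15 methylene has no free allylic C–H; any over-oxidised enal is on the path of step 14.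

Step 14
Reactants: 23 the allylic alcohol from step 13
Product: 25 (3S,5S,7R,8R,10R)-8-acetoxy-5-hydroxy-3-[(Z)-2-methylbut-2-enoyloxy]eudesma-4(15),11(13)-dien-12-oic acid, via enal 24 (not isolated)
Conditions: TEMPO (cat.), PhI(OAc)2, CH2Cl2, 20 °C; then NaClO2, NaH2PO4, 2-methyl-2-butene, t-BuOH/H2O, 20 °C
Reagents that add atoms: sodium chlorite, [Na+].[O-]Cl=O
Why: Oxoammonium oxidation of the primary allylic alcohol, which cannot touch the tertiary C5 alcohol, followed by Pinnick oxidation of the enal with an alkene scavenger.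

Step 15
Reactants: 25 the acid from step 14
Product: 26 methyl (3S,5S,7R,8R,10R)-8-acetoxy-5-hydroxy-3-[(Z)-2-methylbut-2-enoyloxy]eudesma-4(15),11(13)-dien-12-oate (target)
Conditions: Me3SiCHN2, PhMe/MeOH, 0 °C
Reagents that add atoms: (trimethylsilyl)diazomethane, C[Si](C)(C)C=[N+]=[N-]
Why: Methyl esterification of the carboxylic acid with the diazoalkane under near-neutral conditions that should leave both esters, the tertiary allylic alcohol and all alkenes unchanged.

**Compound list**

1 | 1,4-dioxaspiro[4.5]deca-6,9-dien-8-one (p-benzoquinone monoethylene ketal) | O=C1C=CC2(OCCO2)C=C1 | starting material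
2 | potassium trifluoro(prop-1-en-2-yl)borate | [K+].CC(=C)[B-](F)(F)F | starting material
3 | (6R)-6-(prop-1-en-2-yl)-1,4-dioxaspiro[4.5]dec-9-en-8-one | C=C(C)[C@H]1CC(=O)C=CC12OCCO2 | intermediate
4 | (6R,9RS)-9-methyl-6-(prop-1-en-2-yl)-1,4-dioxaspiro[4.5]decan-8-one (C9 epimers) | C=C(C)[C@H]1CC(=O)C(C)CC12OCCO2 | intermediate
5 | (R)-1-phenylethylamine | C[C@@H](N)c1ccccc1 | starting material
6 | N-[(6R)-9-methyl-6-(prop-1-en-2-yl)-1,4-dioxaspiro[4.5]decan-8-ylidene]-(1R)-1-phenylethanamine | C=C(C)[C@H]1CC(=N[C@H](C)c2ccccc2)C(C)CC13OCCO3 | intermediate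
7 | methyl acrylate | C=CC(=O)OC | starting material
8 | methyl 3-[(6R,9R)-9-methyl-8-{[(1R)-1-phenylethyl]imino}-6-(prop-1-en-2-yl)-1,4-dioxaspiro[4.5]decan-9-yl]propanoate | C=C(C)[C@H]1CC(=N[C@H](C)c2ccccc2)[C@](C)(CCC(=O)OC)CC13OCCO3 | intermediate (not isolated)
9 | methyl 3-[(6R,9R)-9-methyl-8-oxo-6-(prop-1-en-2-yl)-1,4-dioxaspiro[4.5]decan-9-yl]propanoate | C=C(C)[C@H]1CC(=O)[C@](C)(CCC(=O)OC)CC12OCCO2 | intermediate
10 | 3-[(6R,9R)-9-methyl-8-oxo-6-(prop-1-en-2-yl)-1,4-dioxaspiro[4.5]decan-9-yl]propanoic acid | C=C(C)[C@H]1CC(=O)[C@](C)(CCC(=O)O)CC12OCCO2 | intermediate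
11 | (6R,9S)-9-ethenyl-9-methyl-6-(prop-1-en-2-yl)-1,4-dioxaspiro[4.5]decan-8-one | C=C(C)[C@H]1CC(=O)[C@](C)(C=C)CC12OCCO2 | intermediate
12 | propanal | CCC=O | starting material
13 | (6R,9R)-9-methyl-9-{3-[(3-methylpyridin-2-yl)imino]pentyl}-6-(prop-1-en-2-yl)-1,4-dioxaspiro[4.5]decan-8-one | C=C(C)[C@H]1CC(=O)[C@](C)(CCC(CC)=Nc2ncccc2C)CC13OCCO3 | intermediate (not isolated)
14 | (7R,10R)-8,8-(ethylenedioxy)eudesma-4,11-dien-3-one | C=C(C)[C@H]1CC2=C(C)C(=O)CC[C@]2(C)CC13OCCO3 | intermediate
15 | (3S,7R,10R)-8,8-(ethylenedioxy)eudesma-4,11-dien-3-ol | C=C(C)[C@H]1CC2=C(C)[C@@H](O)CC[C@]2(C)CC13OCCO3 | intermediate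
16 | angelic acid, (Z)-2-methylbut-2-enoic acid | C/C=C(/C)C(=O)O | starting material
17 | (3S,7R,10R)-8,8-(ethylenedioxy)eudesma-4,11-dien-3-yl (Z)-2-methylbut-2-enoate | C=C(C)[C@H]1CC2=C(C)[C@@H](OC(=O)/C(C)=C\C)CC[C@]2(C)CC13OCCO3 | intermediate
18 | (3S,7R,10R)-8-oxoeudesma-4,11-dien-3-yl (Z)-2-methylbut-2-enoate | C=C(C)[C@H]1CC2=C(C)[C@@H](OC(=O)/C(C)=C\C)CC[C@]2(C)CC1=O | intermediate
19 | lithium (3S,7R,8R,10R)-3-[(Z)-2-methylbut-2-enoyloxy]eudesma-4,11-dien-8-olate | C=C(C)[C@H]1CC2=C(C)[C@@H](OC(=O)/C(C)=C\C)CC[C@]2(C)C[C@H]1[O-].[Li+] | intermediate (not isolated)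
20 | (3S,7R,8R,10R)-8-acetoxyeudesma-4,11-dien-3-yl (Z)-2-methylbut-2-enoate | C=C(C)[C@H]1CC2=C(C)[C@@H](OC(=O)/C(C)=C\C)CC[C@]2(C)C[C@H]1OC(C)=O | intermediate
21 | (3S,5S,7R,8R,10R)-8-acetoxy-5-hydroperoxyeudesma-4(15),11-dien-3-yl (Z)-2-methylbut-2-enoate | C=C(C)[C@H]1C[C@@]2(OO)C(=C)[C@@H](OC(=O)/C(C)=C\C)CC[C@]2(C)C[C@H]1OC(C)=O | intermediate (not isolated)
22 | (3S,5S,7R,8R,10R)-8-acetoxy-5-hydroxyeudesma-4(15),11-dien-3-yl (Z)-2-methylbut-2-enoate | C=C(C)[C@H]1C[C@@]2(O)C(=C)[C@@H](OC(=O)/C(C)=C\C)CC[C@]2(C)C[C@H]1OC(C)=O | intermediate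
23 | (3S,5S,7R,8R,10R)-8-acetoxy-5,12-dihydroxyeudesma-4(15),11(13)-dien-3-yl (Z)-2-methylbut-2-enoate | C=C(CO)[C@H]1C[C@@]2(O)C(=C)[C@@H](OC(=O)/C(C)=C\C)CC[C@]2(C)C[C@H]1OC(C)=O | intermediate
24 | (3S,5S,7R,8R,10R)-8-acetoxy-5-hydroxy-12-oxoeudesma-4(15),11(13)-dien-3-yl (Z)-2-methylbut-2-enoate | C=C(C=O)[C@H]1C[C@@]2(O)C(=C)[C@@H](OC(=O)/C(C)=C\C)CC[C@]2(C)C[C@H]1OC(C)=O | intermediate (not isolated)
25 | (3S,5S,7R,8R,10R)-8-acetoxy-5-hydroxy-3-[(Z)-2-methylbut-2-enoyloxy]eudesma-4(15),11(13)-dien-12-oic acid | C=C(C(=O)O)[C@H]1C[C@@]2(O)C(=C)[C@@H](OC(=O)/C(C)=C\C)CC[C@]2(C)C[C@H]1OC(C)=O | intermediate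
26 | methyl (3S,5S,7R,8R,10R)-8-acetoxy-5-hydroxy-3-[(Z)-2-methylbut-2-enoyloxy]eudesma-4(15),11(13)-dien-12-oate | C=C(C(=O)OC)[C@H]1C[C@@]2(O)C(=C)[C@@H](OC(=O)/C(C)=C\C)CC[C@]2(C)C[C@H]1OC(C)=O | target

**Totals**
Total step count: 15. Longest linear sequence: 15 steps (1 → 26); all other inputs are commercial.

**Steps most likely to fail**

Step 7 (proposed new method). The ketimine may fail to cyclise under the hydroacylation conditions, propanal may condense with itself, or the rhodium hydride may move the isopropenyl double bond. The fallback sets out from acid 10 and comes back at enone 14. Acid 10 is converted with N-hydroxyphthalimide and N,N'-diisopropylcarbodiimide into the N-acyloxyphthalimide F1. A nickel-catalysed decarboxylative ketone synthesis (NiCl2·glyme, 4,4'-di-tert-butyl-2,2'-bipyridine, Zn dust, S-(pyridin-2-yl) propanethioate, THF/DMA) then gives the free 1,5-diketone F2. Pyrrolidine/AcOH in toluene at 80 °C closes F2 to 14 by the aldol condensation of a Robinson annulation. This forms the same two bonds in two separate, known operations.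

Step 12. Hydrogen abstraction from C6 in place of C15, or attack on the beta face, would place the oxygen at C4 or give the 5-beta isomer. The fallback sets out from 20 and comes back at 22. Epoxidation with mCPBA (CH2Cl2, NaHCO3, 0 °C) should take the most electron-rich, tetrasubstituted alkene from the alpha face and give the 4-alpha,5-alpha-epoxide F3. Isomerisation with Me3SiOTf and DBU in toluene, in which the base removes a C15 methyl hydrogen anti to the breaking C4–O bond, should give the 5-alpha trimethylsilyl ether F4 with the C4=C15 methylene. Mild acidic methanolysis (citric acid, MeOH) then gives 22.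

Step 13. The oxidation may lose chemoselectivity between the two 1,1-disubstituted alkenes, attack C7, or run on past the alcohol. The fallback sets out from 22 and comes back at enal 24. Ene-type chlorination with hypochlorous acid (Ca(OCl)2, solid CO2, CH2Cl2/H2O) should give the allylic chloride F5. A Kornblum-type oxidation with N-methylmorpholine N-oxide in MeCN then gives 24, which enters the chlorite stage of step 14.

**Further compounds**
F1 | step 7 | 1,3-dioxoisoindolin-2-yl 3-[(6R,9R)-9-methyl-8-oxo-6-(prop-1-en-2-yl)-1,4-dioxaspiro[4.5]decan-9-yl]propanoate | C=C(C)[C@H]1CC(=O)[C@](C)(CCC(=O)ON2C(=O)c3ccccc3C2=O)CC14OCCO4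
F2 | step 7 | (6R,9R)-9-methyl-9-(3-oxopentyl)-6-(prop-1-en-2-yl)-1,4-dioxaspiro[4.5]decan-8-one | C=C(C)[C@H]1CC(=O)[C@](C)(CCC(=O)CC)CC12OCCO2
F3 | step 12 | (3S,4R,5S,7R,8R,10R)-8-acetoxy-4,5-epoxyeudesm-11-en-3-yl (Z)-2-methylbut-2-enoate (4-alpha,5-alpha-epoxide) | C=C(C)[C@H]1C[C@]23O[C@]3(C)[C@@H](OC(=O)/C(C)=C\C)CC[C@]2(C)C[C@H]1OC(C)=O
F4 | step 12 | (3S,5S,7R,8R,10R)-8-acetoxy-5-(trimethylsilyloxy)eudesma-4(15),11-dien-3-yl (Z)-2-methylbut-2-enoate | C=C(C)[C@H]1C[C@@]2(O[Si](C)(C)C)C(=C)[C@@H](OC(=O)/C(C)=C\C)CC[C@]2(C)C[C@H]1OC(C)=O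
F5 | step 13 | (3S,5S,7R,8R,10R)-8-acetoxy-12-chloro-5-hydroxyeudesma-4(15),11(13)-dien-3-yl (Z)-2-methylbut-2-enoate | C=C(CCl)[C@H]1C[C@@]2(O)C(=C)[C@@H](OC(=O)/C(C)=C\C)CC[C@]2(C)C[C@H]1OC(C)=O
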